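## The problem

Dielsianone (14) is an unsymmetrical benzil. One carbonyl carbon (Cb) carries a 4-methoxyphenyl group; the other (Ca) sits on C6 of a 5-hydroxy-8-methoxy-2,2-dimethyl-2H-chromene (chromene numbering O1, C2 to C8a; ring A is the benzene ring, ring B the pyran). The molecule has no stereocentre, so nothing has to be set or relayed in space, and every selectivity question is one of position. Ring A is pentasubstituted and its three oxygens play three different roles: pyran oxygen on C8a, methyl ether on C8, free phenol on C5 hydrogen-bonded to Ca=O. The fragile parts are the 1,2-diketone (benzilic acid rearrangement in strong alkali, easy reduction to the benzoin, condensation with 1,2-diamines), the electron-rich C3=C4 double bond of ring B (acid, electrophiles, hydrogenation) and the para-related C5 hydroxyl and C8 methoxyl, which strong oxidants turn into a quinone. The skeletal task is the chain C6–Ca–Cb: an arylacetyl unit has to be placed on C6 next to the C5 oxygen and then raised to the diketone. The feature to exploit is that the C5 oxygen, C5, C6, Ca and Cb form a five-atom chain, so one bridging carbon between that oxygen and Cb completes a six-membered ring. An arylacetate ester on the C5 oxygen therefore holds its alpha carbon (the future Cb) within six-membered reach of an ester carbonyl on C6 (the future Ca), and the bridging carbon can be discarded afterwards as CO2.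

## Retrosynthesis

**Ring B last (14 to 11 and 12).** Cutting O1–C2 and C4–C4a of 14 leads to the open benzil 11, 1-(2,4-dihydroxy-5-methoxyphenyl)-2-(4-methoxyphenyl)ethane-1,2-dione, and 3-methylbut-2-enal (12). This is preferred to an early chromene because the C3=C4 double bond then meets no oxidant, Lewis acid or hot alkali. Compound 11 also dictates the regiochemistry. The future C4a is the only free ring carbon ortho to a hydroxyl, and only the hydroxyl that becomes O1 is free, the other being locked in a hydrogen bond to Ca=O. The forward reaction must tolerate a 1,2-diketone, which rules out diamine catalysts and points to pyridine.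

**Diketone back to ketone (11 to 10 to 9).** Removing the Cb oxygen and restoring a benzyl group on the future O1 leads through benzyl ether 10 to deoxybenzoin 9. No carbon–carbon bond is cut, but the most fragile function is exchanged for a robust ketone whose methylene is the only enolisable position and is doubly activated. In the forward direction the oxidation is run with the benzyl ether in place, so the only free phenol is the hydrogen-bonded one. The benzyl group is then removed with BCl3, since hydrogenolysis would reduce the diketone.

**Carbon excision in reverse (9 to 7).** Deoxybenzoin 9 is read as a 3-aryl-4-hydroxycoumarin that has lost one carbon: a carbonyl bridge between the phenol oxygen and the methylene gives 7. In the forward direction hydroxide opens the lactone to keto acid 8, which loses CO2. The neighbouring cut of 9 at C6–Ca, a Friedel–Crafts acylation of 1 by acid 5, is shorter and is kept in reserve. It is not the first choice because it puts an oxidation-prone methoxyresorcinol in hot Lewis acid, gives no control over C- versus O-acylation or over the two open ring positions, and makes the decisive bond intermolecularly. The detour through 7 costs a carbon and several steps. In return every bond forms at a defined atom under mild base, and 7, being as acidic as a carboxylic acid, should be separable by simple extraction.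

**Key cut Ca–Cb (7 to 6).** Cutting the C3–C4 bond of the coumarin opens the pyranone ring to diester 6. There Ca is a methyl ester carbon on the ring and Cb is the alpha carbon of an arylacetate on the adjacent oxygen. Nucleophile (a benzylic ester enolate) and electrophile sit in one molecule, six atoms apart. The forward reaction asks for enolisation without loss of the acyl group and for an irreversible last step, which the acidity of 7 provides.

**Ester cut (6 to 4 and 5).** The phenolic ester C–O bond is cut to give phenol 4 and commercial 4-methoxyphenylacetic acid (5), so the whole anisyl–Cb unit is bought. The coupling must acylate a hydrogen-bonded phenol, hence DMAP catalysis.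

**Ring A building block (4 to 3 to 2 to 1).** Removing the benzyl group (3), the ester methyl (acid 2) and finally Ca itself as CO2 leads to 4-methoxybenzene-1,3-diol (1). A Kolbe–Schmitt reaction is preferred to formylation and oxidation because it brings Ca in at the acid level in one operation, at the carbon ortho to one hydroxyl and para to the other. Benzylation must distinguish the two hydroxyls of 3, which the salicylate hydrogen bond does. This differentiation later decides which oxygen becomes O1 and which the C5 phenol.

## Roads not taken

**Alternative 1: aryne insertion into the C–O bond of acid 5.**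
- Cut and key step: C5–O and C6–Ca are cut at once. Fluoride would release a symmetrical aryne from 4,5-bis(benzyloxy)-2-(trimethylsilyl)phenyl trifluoromethanesulfonate A1. The carboxylate of 5 would add through oxygen, and the aryl anion would attack the adjacent ester carbonyl and open the four-membered intermediate to 1-[4,5-bis(benzyloxy)-2-hydroxyphenyl]-2-(4-methoxyphenyl)ethan-1-one A2.
- Merit: one step gives the 2-hydroxydeoxybenzoin directly from 5 with no carbon to excise. In bond economy this is better than the chosen plan, which spends steps 4 to 6 on the same connection.
- Weak points: A1 is itself a multistep compound. The aryne must be symmetrical to avoid regioisomers, so both flanking oxygens arrive as benzyl ethers, whereas 14 needs one as the C8 methyl ether and the other as the pyran oxygen. After debenzylation the hydroxyl para to the ketone is the more acidic and would be methylated first, which is the wrong one. An unsymmetrical benzyloxy/methoxy aryne would not discriminate, since both substituents are remote from the aryne carbons. Proton transfer from the acidic methylene of 5 to the aryl anion would divert material to the simple aryl ester.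
- Comparison: against the shorter key step, the chosen plan offers a ring A oxygen pattern that is differentiated from compound 1 onwards, and cheap reagents.

**Alternative 2: borono-Mannich alkenylation and oxa-electrocyclisation.**
- Cut and key step: ring B is cut at C3–C4 and O1–C2. 2-Hydroxy-3-methoxy-6-(methoxymethoxy)benzaldehyde A3, dibenzylamine A4 and (2-methylprop-1-en-1-yl)boronic acid A5 would give an allylic amine. On heating it would lose the amine to an ortho-quinone methide that closes to 8-methoxy-5-(methoxymethoxy)-2,2-dimethyl-2H-chromene A6.
- Merit: ring B is placed by the position of the aldehyde, not by substrate bias, and under milder conditions than hot pyridine. For ring B alone this road is at least as good as step 9 of the chosen plan.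
- Weak points: the step leaves the real problem, the C6–Ca–Cb chain, untouched. From A6, C6 would have to be metalated next to the acetal oxygen, in competition with C7 next to the methoxyl, and acylated with an arylglyoxyl or arylacetyl electrophile. The chromene double bond would have to survive that chemistry, any later oxidation and the acidic removal of the acetal. A3 is not a commercial compound.
- Comparison: the chosen plan carries the sensitive chromene through no step at all, because it is formed last. The price is reliance on hydrogen-bond control in the final annulation.

**Alternative 3: chromium carbene benzannulation.**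
- Cut and key step: ring A is cut at C8–C7, C6–C5 and C5–C4a, with C5 coming from carbon monoxide. The zerovalent chromium carbene complex pentacarbonyl[(6,6-dimethyl-5,6-dihydro-4H-pyran-2-yl)(methoxy)methylidene]chromium, (CO)5Cr=C(OMe)R, A7 would take up the terminal triple bond of 1-(buta-1,3-diyn-1-yl)-4-methoxybenzene A8 and one CO ligand. The product would be 8-methoxy-6-[(4-methoxyphenyl)ethynyl]-2,2-dimethyl-3,4-dihydro-2H-chromen-5-ol A9.
- Merits: all substituents of ring A are placed in one step by the known regiochemistry of alkyne insertion (larger substituent next to the new phenol). The diketone is carried as an alkyne, which needs only an alkyne-to-diketone oxidation, not the oxidation of a methylene beside a free phenol. On that point it is better than step 7 of the chosen plan.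
- Weak points: stoichiometric chromium, and a carbene complex that must be made from a lithiated dihydropyran. The terminal aryl diyne is of limited stability. The product is a chroman, so C3=C4 must be introduced afterwards by dehydrogenation with a quinone oxidant, in the presence of a para-methoxyphenol that the same oxidant would convert into a quinone. The route is longer overall.
- Comparison: the chosen plan uses no stoichiometric transition metal and forms ring B directly at the right oxidation level. The price is one wasted carbon and a Riley oxidation.

Key step: step 5

Assumption: 4-methoxybenzene-1,3-diol (1) is taken to be purchasable; as an easily oxidised hydroxyquinol ether it is handled under inert gas.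

## Route

Step 1
Reactants: 1 4-methoxybenzene-1,3-diol
Product: 2 2,4-dihydroxy-5-methoxybenzoic acid
Conditions: KHCO3, H2O, CO2 (1 atm), 95 °C; then HCl, 0 °C
Reagents that add atoms: carbon dioxide, O=C=O (supplied as the gas and as KHCO3, [K+].OC([O-])=O)
Why: Kolbe–Schmitt carboxylation under aqueous hydrogencarbonate conditions; the resorcinol anion is carboxylated at the carbon ortho to one hydroxyl and para to the other, which in 1 is C6 because C4 carries the methoxyl. 4-Substituted resorcinols are known to react at this position, and the hindered carbon between the hydroxyls reacts only under harsher conditions.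

Step 2
Reactants: 2 2,4-dihydroxy-5-methoxybenzoic acid
Product: 3 methyl 2,4-dihydroxy-5-methoxybenzoate
Conditions: MeOH, H2SO4 (cat.), reflux
Reagents that add atoms: methanol, CO
Why: Fischer esterification; the phenols do not react, and the hydrogen bond of the salicylic acid only slows the reaction.

Step 3
Reactants: 3 methyl 2,4-dihydroxy-5-methoxybenzoate
Product: 4 methyl 4-(benzyloxy)-2-hydroxy-5-methoxybenzoate
Conditions: BnBr (1.05 equiv), K2CO3, acetone, reflux
Reagents that add atoms: benzyl bromide, BrCc1ccccc1
Why: Williamson etherification with one equivalent of halide; the 4-hydroxyl (para to the ester, not hydrogen-bonded) is the more acidic and more nucleophilic phenol, while the 2-hydroxyl is held by the ester carbonyl, a selectivity routinely used with 2,4-dihydroxybenzoates.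

Step 4
Reactants: 4 methyl 4-(benzyloxy)-2-hydroxy-5-methoxybenzoate; 5 4-methoxyphenylacetic acid
Product: 6 methyl 4-(benzyloxy)-5-methoxy-2-{[2-(4-methoxyphenyl)acetyl]oxy}benzoate
Conditions: DCC, DMAP (cat.), CH2Cl2, 0 °C to rt
Reagents that add atoms: none
Why: Steglich esterification; the acylpyridinium formed from 5, DCC and DMAP acylates the remaining hydrogen-bonded phenol, and nothing else in 4 is nucleophilic.

Step 5
Reactants: 6 methyl 4-(benzyloxy)-5-methoxy-2-{[2-(4-methoxyphenyl)acetyl]oxy}benzoate
Product: 7 7-(benzyloxy)-4-hydroxy-6-methoxy-3-(4-methoxyphenyl)-2H-chromen-2-one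
Conditions: KOtBu (2.2 equiv), THF, 0 °C to rt; then 1 M HCl
Reagents that add atoms: none
Why: KOtBu removes the proton of the methylene that is both benzylic and alpha to the aryl ester, giving the ester enolate. Its carbon, the future Cb, adds to the carbonyl of the neighbouring methyl ester, the future Ca, in a 6-exo-trig closure: the new pyranone ring holds six atoms and the attacked C=O lies outside it. The tetrahedral intermediate expels methoxide, and the keto form of 7 is deprotonated at once to the delocalised 4-oxidocoumarin, an acid-base step that makes the Claisen condensation irreversible; acid then liberates 7. The closest known reaction type is the Dieckmann-type intramolecular Claisen condensation of methyl 2-(arylacetoxy)benzoates to 3-aryl-4-hydroxycoumarins, a relative of the Baker–Venkataraman acyl transfer. No stereocentre is formed. The selectivity needed is C-acylation inside the molecule rather than loss of the arylacetyl group by alkoxide attack on the activated aryl ester or by ketene expulsion from its enolate. It is secured by a hindered base in more than two equivalents, so that 6 is fully enolised before methoxide appears, by the six-membered transition state, and by the benzyl ether, which leaves no second ester or free phenoxide for acyl exchange. Phenoxide and ketene that do form by reversible fragmentation can recombine to the same enolate, and the acidic product is separated from neutral by-products by base extraction.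

Step 6
Reactants: 7 7-(benzyloxy)-4-hydroxy-6-methoxy-3-(4-methoxyphenyl)-2H-chromen-2-one
Product: 9 1-[4-(benzyloxy)-2-hydroxy-5-methoxyphenyl]-2-(4-methoxyphenyl)ethan-1-one, via keto acid 8 (not isolated)
Conditions: NaOH (10% aq.), EtOH, reflux, N2; then HCl, 50 °C
Reagents that add atoms: water, O (as hydroxide; its oxygen is carried by intermediate 8 and leaves with the CO2)
Why: Alkaline cleavage of a 4-hydroxycoumarin; hydroxide opens the lactone to the salt of keto acid 8, which loses CO2 on acidification and warming, the classical degradation of 3-aryl-4-hydroxycoumarins to 2-hydroxydeoxybenzoins. Benzyl and methyl aryl ethers are stable to hot aqueous alkali, and air is excluded because the enolisable product autoxidises in base.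

Step 7
Reactants: 9 1-[4-(benzyloxy)-2-hydroxy-5-methoxyphenyl]-2-(4-methoxyphenyl)ethan-1-one
Product: 10 1-[4-(benzyloxy)-2-hydroxy-5-methoxyphenyl]-2-(4-methoxyphenyl)ethane-1,2-dione
Conditions: SeO2 (1.5 equiv), 1,4-dioxane/H2O, reflux
Reagents that add atoms: selenium dioxide, O=[Se]=O
Why: Riley oxidation; SeO2 attacks the enol of the ketone at its only enolisable position, the methylene that is both benzylic and alpha to the carbonyl, and the selenium intermediate collapses to the 1,2-diketone. The phenol is tempered by its hydrogen bond to the carbonyl and the other ring oxygens are capped as ethers.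

Step 8
Reactants: 10 1-[4-(benzyloxy)-2-hydroxy-5-methoxyphenyl]-2-(4-methoxyphenyl)ethane-1,2-dione
Product: 11 1-(2,4-dihydroxy-5-methoxyphenyl)-2-(4-methoxyphenyl)ethane-1,2-dione
Conditions: BCl3 (3 equiv), C6HMe5 (3 equiv), CH2Cl2, −78 °C; then H2O
Reagents that add atoms: none
Why: Lewis-acid debenzylation with a cation scavenger; BCl3 cleaves the aryl benzyl ether at −78 °C and pentamethylbenzene traps the benzyl cation, so the electron-rich ring is not benzylated, while the methyl ethers, neither of them chelated to a carbonyl, stay intact at this temperature. Hydrogenolysis is avoided because it would reduce the diketone to the benzoin.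

Step 9
Reactants: 11 1-(2,4-dihydroxy-5-methoxyphenyl)-2-(4-methoxyphenyl)ethane-1,2-dione; 12 3-methylbut-2-enal
Product: 14 dielsianone [1-(5-hydroxy-8-methoxy-2,2-dimethyl-2H-chromen-6-yl)-2-(4-methoxyphenyl)ethane-1,2-dione], via ortho-quinone methide 13 (not isolated)
Conditions: pyridine, 120 °C, sealed tube (12 in excess)
Reagents that add atoms: none
Why: Pyridine-mediated chromene annulation of a resorcinol with an enal; the ring carbon between the two hydroxyls (the only free position ortho to a hydroxyl) condenses with the aldehyde carbon of 12, loss of water gives ortho-quinone methide 13, and oxa-6π electrocyclisation closes ring B. The oxygen para to the ketone closes the ring because the other hydroxyl stays hydrogen-bonded to Ca=O and ends as the C5 phenol, the known outcome with 2,4-dihydroxyaryl ketones. Pyridine is used instead of a primary-amine catalyst because 1,2-diamines condense with the diketone.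

## Compound list

1 | 4-methoxybenzene-1,3-diol | COc1ccc(O)cc1O | starting material
2 | 2,4-dihydroxy-5-methoxybenzoic acid | COc1cc(C(=O)O)c(O)cc1O | intermediate
3 | methyl 2,4-dihydroxy-5-methoxybenzoate | COC(=O)c1cc(OC)c(O)cc1O | intermediate
4 | methyl 4-(benzyloxy)-2-hydroxy-5-methoxybenzoate | COC(=O)c1cc(OC)c(OCc2ccccc2)cc1O | intermediate
5 | 4-methoxyphenylacetic acid | COc1ccc(CC(=O)O)cc1 | starting material
6 | methyl 4-(benzyloxy)-5-methoxy-2-{[2-(4-methoxyphenyl)acetyl]oxy}benzoate | COC(=O)c1cc(OC)c(OCc2ccccc2)cc1OC(=O)Cc1ccc(OC)cc1 | intermediate
7 | 7-(benzyloxy)-4-hydroxy-6-methoxy-3-(4-methoxyphenyl)-2H-chromen-2-one | COc1ccc(-c2c(O)c3cc(OC)c(OCc4ccccc4)cc3oc2=O)cc1 | intermediate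
8 | 3-[4-(benzyloxy)-2-hydroxy-5-methoxyphenyl]-2-(4-methoxyphenyl)-3-oxopropanoic acid (racemic) | COc1ccc(C(C(=O)O)C(=O)c2cc(OC)c(OCc3ccccc3)cc2O)cc1 | intermediate (not isolated)
9 | 1-[4-(benzyloxy)-2-hydroxy-5-methoxyphenyl]-2-(4-methoxyphenyl)ethan-1-one | COc1ccc(CC(=O)c2cc(OC)c(OCc3ccccc3)cc2O)cc1 | intermediate
10 | 1-[4-(benzyloxy)-2-hydroxy-5-methoxyphenyl]-2-(4-methoxyphenyl)ethane-1,2-dione | COc1ccc(C(=O)C(=O)c2cc(OC)c(OCc3ccccc3)cc2O)cc1 | intermediate
11 | 1-(2,4-dihydroxy-5-methoxyphenyl)-2-(4-methoxyphenyl)ethane-1,2-dione | COc1ccc(C(=O)C(=O)c2cc(OC)c(O)cc2O)cc1 | intermediate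
12 | 3-methylbut-2-enal | CC(C)=CC=O | starting material
13 | 1-[(3Z)-2-hydroxy-5-methoxy-3-(3-methylbut-2-en-1-ylidene)-4-oxocyclohexa-1,5-dien-1-yl]-2-(4-methoxyphenyl)ethane-1,2-dione | CC(C)=C\C=C1/C(=O)C(OC)=CC(C(=O)C(=O)c2ccc(OC)cc2)=C1O | intermediate (not isolated)
14 | dielsianone, 1-(5-hydroxy-8-methoxy-2,2-dimethyl-2H-chromen-6-yl)-2-(4-methoxyphenyl)ethane-1,2-dione | COc1ccc(C(=O)C(=O)c2cc(OC)c3c(c2O)C=CC(C)(C)O3)cc1 | target

## Count and risks

Total step count: 9. Longest linear sequence: 9 steps (1 to 14); 5 and 12 are bought and enter at steps 4 and 9.

**Step 5 (key step).** The most likely failure is loss of the arylacetyl group before ring closure: alkoxide attack on the activated aryl ester, or ketene expulsion from its enolate, would return phenol 4. Fallback: the C6–Ca bond is made in place of Ca–Cb. Diol 1 and acid 5 are heated in BF3·OEt2 (Friedel–Crafts acylation at the carbon ortho to one hydroxyl and para to the other) to give 1-(2,4-dihydroxy-5-methoxyphenyl)-2-(4-methoxyphenyl)ethan-1-one F1. Its non-chelated hydroxyl is then benzylated (BnBr, K2CO3, acetone). This sets out from 1 and 5 and comes back to the route at 9, replacing steps 1 to 6.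

**Step 6.** Hydroxide may add to the C4 carbonyl and not to the lactone, so that retro-Claisen cleavage of the new Ca–Cb bond competes with opening. The delocalised 4-oxidocoumarin may also simply resist attack, and the product can autoxidise in hot alkali if air enters. Fallback: the vinylogous acid is destroyed before the carbon is excised. Coumarin 7 is hydroxylated at C3 with dimethyldioxirane in acetone at 0 °C (Rubottom-type oxidation of the enol) to 7-(benzyloxy)-3-hydroxy-6-methoxy-3-(4-methoxyphenyl)chromane-2,4-dione F2. Its lactone is no longer stabilised and should open in aqueous NaHCO3/THF with loss of CO2 to the benzoin 1-[4-(benzyloxy)-2-hydroxy-5-methoxyphenyl]-2-hydroxy-2-(4-methoxyphenyl)ethan-1-one F3. Oxidation of this alpha-hydroxy ketone with Cu(OAc)2 (cat.) and NH4NO3 in aqueous acetic acid gives 10. This sets out from 7 and comes back at 10, so step 7 is bypassed as well.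

**Step 7.** The free ortho phenol and the electron-rich ring may take part: electrophilic selenium may attack the ring, the para-methoxyphenol unit may be oxidised towards a quinone, or the diketone may be cleaved further. Fallback: the phenol is masked before oxidation. Deoxybenzoin 9 is benzylated (BnBr, K2CO3, DMF, 80 °C) to 1-[2,4-bis(benzyloxy)-5-methoxyphenyl]-2-(4-methoxyphenyl)ethan-1-one F4. Riley oxidation then gives 1-[2,4-bis(benzyloxy)-5-methoxyphenyl]-2-(4-methoxyphenyl)ethane-1,2-dione F5, and both benzyl groups are removed with BCl3 and pentamethylbenzene. This sets out from 9 and comes back at 11.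

**Step 9.** Condensation may be slow because the ketoacyl group lowers the nucleophilicity of the ring carbon between the hydroxyls, so that self-condensation of 12 and thermal degradation of the diketone in hot pyridine take over. Closure on the hydrogen-bonded oxygen is a lesser risk. Fallback: the pyran ring is built by O-alkylation and sigmatropic rearrangement. The non-chelated hydroxyl of 11 is alkylated with 3-chloro-3-methylbut-1-yne (K2CO3, KI, acetone, reflux) to 1-{2-hydroxy-5-methoxy-4-[(2-methylbut-3-yn-2-yl)oxy]phenyl}-2-(4-methoxyphenyl)ethane-1,2-dione F6. Heating in N,N-diethylaniline brings about aromatic propargyl Claisen rearrangement to the only free ortho carbon, 1,5-hydrogen shift and oxa-6π closure. This sets out from 11 and comes back at 14.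

## Further compounds

F1 | step 5 | 1-(2,4-dihydroxy-5-methoxyphenyl)-2-(4-methoxyphenyl)ethan-1-one | COc1ccc(CC(=O)c2cc(OC)c(O)cc2O)cc1
F2 | step 6 | 7-(benzyloxy)-3-hydroxy-6-methoxy-3-(4-methoxyphenyl)chromane-2,4-dione (racemic) | COc1ccc(C2(O)C(=O)Oc3cc(OCc4ccccc4)c(OC)cc3C2=O)cc1
F3 | step 6 | 1-[4-(benzyloxy)-2-hydroxy-5-methoxyphenyl]-2-hydroxy-2-(4-methoxyphenyl)ethan-1-one (racemic) | COc1ccc(C(O)C(=O)c2cc(OC)c(OCc3ccccc3)cc2O)cc1
F4 | step 7 | 1-[2,4-bis(benzyloxy)-5-methoxyphenyl]-2-(4-methoxyphenyl)ethan-1-one | COc1ccc(CC(=O)c2cc(OC)c(OCc3ccccc3)cc2OCc2ccccc2)cc1
F5 | step 7 | 1-[2,4-bis(benzyloxy)-5-methoxyphenyl]-2-(4-methoxyphenyl)ethane-1,2-dione | COc1ccc(C(=O)C(=O)c2cc(OC)c(OCc3ccccc3)cc2OCc2ccccc2)cc1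
F6 | step 9 | 1-{2-hydroxy-5-methoxy-4-[(2-methylbut-3-yn-2-yl)oxy]phenyl}-2-(4-methoxyphenyl)ethane-1,2-dione | COc1ccc(C(=O)C(=O)c2cc(OC)c(OC(C)(C)C#C)cc2O)cc1
A1 | alternative 1 | 4,5-bis(benzyloxy)-2-(trimethylsilyl)phenyl trifluoromethanesulfonate | C[Si](C)(C)c1cc(OCc2ccccc2)c(OCc2ccccc2)cc1OS(=O)(=O)C(F)(F)F
A2 | alternative 1 | 1-[4,5-bis(benzyloxy)-2-hydroxyphenyl]-2-(4-methoxyphenyl)ethan-1-one | COc1ccc(CC(=O)c2cc(OCc3ccccc3)c(OCc3ccccc3)cc2O)cc1
A3 | alternative 2 | 2-hydroxy-3-methoxy-6-(methoxymethoxy)benzaldehyde | COCOc1ccc(OC)c(O)c1C=O
A4 | alternative 2 | dibenzylamine | C(NCc1ccccc1)c1ccccc1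
A5 | alternative 2 | (2-methylprop-1-en-1-yl)boronic acid | CC(C)=CB(O)O
A6 | alternative 2 | 8-methoxy-5-(methoxymethoxy)-2,2-dimethyl-2H-chromene | COCOc1ccc(OC)c2c1C=CC(C)(C)O2
A7 | alternative 3 | pentacarbonyl[(6,6-dimethyl-5,6-dihydro-4H-pyran-2-yl)(methoxy)methylidene]chromium | COC(C1=CCCC(C)(C)O1)=[Cr](=C=O)(=C=O)(=C=O)(=C=O)=C=O
A8 | alternative 3 | 1-(buta-1,3-diyn-1-yl)-4-methoxybenzene | COc1ccc(C#CC#C)cc1
A9 | alternative 3 | 8-methoxy-6-[(4-methoxyphenyl)ethynyl]-2,2-dimethyl-3,4-dihydro-2H-chromen-5-ol | COc1ccc(C#Cc2cc(OC)c3c(c2O)CCC(C)(C)O3)cc1
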